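## Analysis of the target

Compound 29 is a (3R)-isoflavan: aromatic ring A is fused to the oxygen heterocycle ring C (a chroman), and the resorcinol ring B sits on C3. Ring A is substituted on three neighbouring carbons: C8a carries the ring oxygen O1, C8 a 3-hydroxy-3-methylbutyl chain and C7 a free hydroxyl. Ring B carries hydroxyls at C2' and C4' and a 1,1-dimethylallyl (2-methylbut-3-en-2-yl) group at C5'. C3 is the only stereocentre, so there is no relative configuration to control; it is benzylic to ring B only and has no carbonyl neighbour in the target, so it is configurationally safe once the carbonyl chemistry is over. Three groups are sensitive: the tertiary alcohol close to the C7 phenol (acid closes a 2,2-dimethylchroman), the terminal alkene on a quaternary carbon ortho to the C4' phenol (acid closes a dihydrobenzofuran, hydrogen saturates it), and the oxidisable free resorcinol. Acid-labile and hydrogenolytic protecting groups are therefore excluded at the end. The difficulty is to place a carbon chain on C8 between two oxygen-bearing carbons and to set a stereocentre that has no functional handle. The strategy rests on C8a and C8: they are adjacent carbons of ring A flanked by the C7 oxygen, so they can be the two carbons of an aryne. O1 then arrives at C8a as a tethered alkoxide, and the carbanion left at C8 opens 2,2-dimethyloxetane (23), whose ring-opened form is the side chain.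

## Retrosynthetic reasoning

**29 back to 27 (protecting groups).** The last two operations only unmask phenols. Ring B is carried as its bis(silyl ether) and O7 as an allyl ether, because fluoride and a zerovalent palladium catalyst with an amine allyl acceptor are neutral. They leave the tertiary alcohol, the 1,1-dimethylallyl group and C3 alone, so 29 comes from 28 and 28 from 27.

**27 back to 22 and 23 (O1–C8a and C8–CH2).** Both bonds at the crowded edge of ring A are cut at once. Cutting here and not at O1–C2 avoids having to alkylate an arene carbon between two oxygens, and the chain does not have to be carried through the synthesis. The forward reaction has to turn the 2-iodoaryl sulfonate of 22 into the C8–C8a aryne and let the tethered alkoxide add at C8a to close ring C. The arylmagnesium left at C8 must then open 23 at its CH2–O carbon. The positions of both new bonds are fixed by where iodine and sulfonate sit in 22.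

**22 back to 19 and 7 (C3–C4).** The stereocentre is made by alkylating the enolate of the arylacetyl imide 19 with the benzyl bromide 7, followed by reductive removal of the auxiliary from 21. This cut puts the stereocentre next to a carbonyl only for two steps. After reduction to 22 it can no longer epimerise. The ring B aryl group outranks the incoming benzyl group, so the (R)-auxiliary 17 is required for the R centre.

**7 back to 1 (ring A).** The bromide 7 comes from the aldehyde 5 by reduction to 6 and bromination. The 1,2,3,4-pattern of 5 (CH2 precursor, iodine, sulfonate, allyl ether) is written onto isovanillin (1). Iodination between the formyl and hydroxyl groups gives 2, while no alkene is yet present. The hydroxyl is then sulfonylated (3), the methyl ether cleaved (4) and the freed phenol allylated (5). At each stage only one phenol is free, so no regiochemical choice arises.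

**19 back to 16 and 17, and 16 back to 8 and 9 (ring B).** The imide 19 is the acylation product of the auxiliary 17 with the arylacetic acid 16. The acid is the one-carbon homologue of the aldehyde 13 by way of the enol ether 14. The 1,1-dimethylallyl group of 13 is the product of an aromatic Claisen rearrangement of the prenyl ether 11, which inverts the allyl unit and delivers it ortho to O4'. The prenyl ether comes from 2,4-dihydroxybenzaldehyde (8) and prenyl bromide (9). The hydrogen-bonded 2-hydroxyl of 8 stays free during prenylation (10) and is then silylated (11), so that chelation does not steer the rearrangement to C3. After the rearrangement (12) the second silyl group is added (13).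

## Alternatives that were turned down

**Alternative 1: ring A by benzannulation of a diazo ketone with a siloxyalkyne.**
- Disconnection: C8a–C8, C6–C7 and C4a–C8a, which builds ring A from open-chain pieces. The (E)-diazo enone A2 brings C4a, C5, C6, C8a and the complete C3 side arm. The siloxyalkyne A3 brings C7 with its oxygen and C8 with the chain.
- Forward key step: irradiation of A2 triggers a Wolff rearrangement to a vinylketene. This adds A3 in a [2+2] reaction, and 4π opening, 6π closure and tautomerisation give the phenol A1 (free C8a hydroxyl, silyl ether at C7, chain at C8).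
- For it: the mechanism dictates the 1,2,3-pattern, the reaction class is established for siloxyalkynes, and the chain enters as an ordinary alkyne substituent.
- Against it: it builds a benzene ring that can be bought. A2 still needs the stereocentre from auxiliary chemistry before the enone and diazo ketone are constructed, and the photolysis runs beside a terminal alkene and electron-rich arenes. Ring C is still open in A1. One primary silyl ether must be cleaved selectively beside four other silyl ethers, ring C closed, and three kinds of silyl group removed.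
- Comparison: this alternative is stronger on precedent for the key step and on certainty of regiochemistry. The chosen route offers a purchased ring A, ring C and the chain in one operation, two steps after the key step and only two kinds of protecting group.

**Alternative 2: carbene C–H insertion through a temporary O2' tether.**
- Disconnection: C3–C4, after ring A has been tied through its benzylic carbon to O2' of ring B as a benzyl ether.
- Forward key step: with Rh2(S-PTTL)4 the aryldiazoacetate A5 gives a rhodium carbene at C3. It inserts into the benzylic C–H next to the ether oxygen and closes the cis-dihydrobenzofuran ester A4 ((2R,3S) in benzofuran numbering).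
- For it: the stereocentre is set catalytically, insertion next to an ether oxygen at a benzylic site is strongly favoured, and the class is well known.
- Against it: the ring that closes is not in the target. The C4–O2' bond must later be cleaved reductively without touching the terminal alkene. C3 in A4 is benzylic and next to an ester, so cis-to-trans epimerisation would erase the one stereocentre that matters. Ester reduction and ring C closure are further steps, and the C8 chain of ring A has to be installed by separate, crowded arene chemistry.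
- Comparison: this alternative is stronger on catalytic asymmetric induction. The chosen route offers a stereocentre that cannot epimerise after step 15, no reductive C–O cleavage, and a key step that solves the ring A pattern and ring C together.

**Alternative 3: conjunctive coupling of both aryl rings onto vinylboron.**
- Disconnection: C3–C1' and C4–C4a, both to the two carbons of vinylboronic ester A7.
- Forward key step: the ring B aryllithium A9 adds to A7 to give a boronate complex. With Pd(OAc)2 and MandyPhos the ring A bromide A8 adds oxidatively, and the divalent arylpalladium species induces a 1,2-shift of ring B from boron to C3. Reductive elimination forms C4–C4a and gives the (R)-boronate A6.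
- For it: it is the most convergent plan, with three components, two C–C bonds and the stereocentre in one catalytic step.
- Against it: boron ends on C3 where the target has C2, so a Matteson one-carbon homologation and an oxidation must follow before ring C can close. A8 and A9 are both ortho-substituted, and bromides are the less suitable electrophiles for this class. The acetal groups on ring B need acid for removal, which endangers both sensitive pairs of the target. A8 with its C8 chain is itself a multistep compound.
- Comparison: this alternative is stronger on convergence and catalytic enantiocontrol. The chosen route offers chain and ring C in one operation from a simple benzaldehyde-derived ring A, an acid-free end game and a dependable auxiliary alkylation.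

Key step: step 16

## Route

Assumption: C3 is R by the CIP ranking CH2O > ring B aryl > CH2 of ring A > H, which is why the (R)-configured auxiliary 17 is used.

Step 1
Reactants: 1 isovanillin (3-hydroxy-4-methoxybenzaldehyde)
Product: 2 3-hydroxy-2-iodo-4-methoxybenzaldehyde
Conditions: ICl, pyridine, 1,4-dioxane, 0 °C to rt
Reagents that add atoms: iodine monochloride, ClI
Why: Electrophilic aromatic iodination of a phenol; the hydroxyl directs to its free ortho carbon C2, the established site for isovanillin, and no alkene is yet present that ICl could attack.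

Step 2
Reactants: 2 3-hydroxy-2-iodo-4-methoxybenzaldehyde
Product: 3 3-formyl-2-iodo-6-methoxyphenyl 4-chlorobenzenesulfonate
Conditions: 4-ClC6H4SO2Cl, Et3N, DMAP (cat.), CH2Cl2, 0 °C to rt
Reagents that add atoms: 4-chlorobenzenesulfonyl chloride, O=S(=O)(Cl)c1ccc(Cl)cc1
Why: O-Sulfonylation of the only free phenol; the arenesulfonate next to iodine is the leaving group needed later for magnesium-induced aryne formation.

Step 3
Reactants: 3 3-formyl-2-iodo-6-methoxyphenyl 4-chlorobenzenesulfonate
Product: 4 3-formyl-6-hydroxy-2-iodophenyl 4-chlorobenzenesulfonate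
Conditions: BBr3, CH2Cl2, −78 to 0 °C; then H2O
Reagents that add atoms: none
Why: Lewis acid cleavage of an aryl methyl ether (bromide attacks the methyl group of the boron-complexed ether); aryl sulfonate, aryl iodide and aldehyde should tolerate BBr3 at low temperature, and the phenol set free is the only one in the molecule.

Step 4
Reactants: 4 3-formyl-6-hydroxy-2-iodophenyl 4-chlorobenzenesulfonate
Product: 5 6-(allyloxy)-3-formyl-2-iodophenyl 4-chlorobenzenesulfonate
Conditions: allyl bromide, K2CO3, DMF, rt
Reagents that add atoms: allyl bromide, C=CCBr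
Why: Williamson ether synthesis on the single phenol; its phenoxide is stabilised by the para formyl group, so it has no drive to take over the neighbouring sulfonyl group and the regiochemistry is unambiguous.

Step 5
Reactants: 5 6-(allyloxy)-3-formyl-2-iodophenyl 4-chlorobenzenesulfonate
Product: 6 6-(allyloxy)-3-(hydroxymethyl)-2-iodophenyl 4-chlorobenzenesulfonate
Conditions: NaBH4, MeOH/THF, 0 °C
Reagents that add atoms: none
Why: Chemoselective borohydride reduction of the aldehyde; aryl sulfonate, aryl iodide and allyl ether are inert to NaBH4.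

Step 6
Reactants: 6 6-(allyloxy)-3-(hydroxymethyl)-2-iodophenyl 4-chlorobenzenesulfonate
Product: 7 6-(allyloxy)-3-(bromomethyl)-2-iodophenyl 4-chlorobenzenesulfonate
Conditions: CBr4, PPh3, CH2Cl2, 0 °C
Reagents that add atoms: carbon tetrabromide, BrC(Br)(Br)Br
Why: Appel reaction; the primary benzylic alcohol is converted into the bromide under neutral conditions that spare the sulfonate and the allyl ether.

Step 7
Reactants: 8 2,4-dihydroxybenzaldehyde; 9 1-bromo-3-methylbut-2-ene (prenyl bromide)
Product: 10 2-hydroxy-4-[(3-methylbut-2-en-1-yl)oxy]benzaldehyde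
Conditions: K2CO3, acetone, reflux
Reagents that add atoms: none
Why: Williamson etherification selective for the 4-hydroxyl; the 2-hydroxyl is held in a hydrogen bond to the formyl group and is the less reactive one.

Step 8
Reactants: 10 2-hydroxy-4-[(3-methylbut-2-en-1-yl)oxy]benzaldehyde
Product: 11 2-(tert-butyldimethylsilyloxy)-4-[(3-methylbut-2-en-1-yl)oxy]benzaldehyde
Conditions: TBSCl, imidazole, DMF, rt
Reagents that add atoms: tert-butyldimethylsilyl chloride, CC(C)(C)[Si](C)(C)Cl
Why: Silylation of the chelated phenol; removing the hydrogen bond to the carbonyl removes the bond fixation that would otherwise send the next rearrangement to C3.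

Step 9
Reactants: 11 2-(tert-butyldimethylsilyloxy)-4-[(3-methylbut-2-en-1-yl)oxy]benzaldehyde
Product: 12 2-(tert-butyldimethylsilyloxy)-4-hydroxy-5-(2-methylbut-3-en-2-yl)benzaldehyde
Conditions: PhNEt2, 190 °C, degassed
Reagents that add atoms: none
Why: Aromatic Claisen rearrangement ([3,3]-sigmatropic shift, then tautomerisation) inverts the prenyl unit to the 1,1-dimethylallyl group; migration should go to the less hindered ortho carbon C5 and not to C3 between two oxygen substituents, as in related 2-alkoxy-4-prenyloxybenzaldehydes, and the basic solvent suppresses acid-induced cyclisation of the product phenol.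

Step 10
Reactants: 12 2-(tert-butyldimethylsilyloxy)-4-hydroxy-5-(2-methylbut-3-en-2-yl)benzaldehyde
Product: 13 2,4-bis(tert-butyldimethylsilyloxy)-5-(2-methylbut-3-en-2-yl)benzaldehyde
Conditions: TBSOTf, 2,6-lutidine, CH2Cl2, 0 °C
Reagents that add atoms: tert-butyldimethylsilyl trifluoromethanesulfonate, CC(C)(C)[Si](C)(C)OS(=O)(=O)C(F)(F)F
Why: Silylation of a phenol hindered by the neighbouring quaternary carbon, for which the silyl triflate is the appropriate reagent.

Step 11
Reactants: 13 2,4-bis(tert-butyldimethylsilyloxy)-5-(2-methylbut-3-en-2-yl)benzaldehyde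
Product: 14 1,5-bis(tert-butyldimethylsilyloxy)-2-(2-methoxyethenyl)-4-(2-methylbut-3-en-2-yl)benzene (E/Z mixture)
Conditions: Ph3P(CH2OMe)Cl, KN(SiMe3)2, THF, 0 °C to rt
Reagents that add atoms: (methoxymethyl)triphenylphosphonium chloride, COC[P+](c1ccccc1)(c1ccccc1)c1ccccc1.[Cl-]
Why: Wittig olefination with the methoxymethylene ylide adds the one carbon of the future carboxyl group; the alkene geometry is irrelevant because both isomers hydrolyse to the same aldehyde.

Step 12
Reactants: 14 1,5-bis(tert-butyldimethylsilyloxy)-2-(2-methoxyethenyl)-4-(2-methylbut-3-en-2-yl)benzene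
Product: 16 2-[2,4-bis(tert-butyldimethylsilyloxy)-5-(2-methylbut-3-en-2-yl)phenyl]acetic acid, via arylacetaldehyde 15 (not isolated)
Conditions: 1 M HCl, THF, rt; then NaClO2, NaH2PO4, 2-methyl-2-butene, t-BuOH/H2O, 0 °C to rt
Reagents that add atoms: water, O; sodium chlorite, [Na+].[O-]Cl=O
Why: Enol ether hydrolysis gives the labile arylacetaldehyde 15, which is oxidised without isolation (Pinnick oxidation); the alkene scavenger takes up HOCl and so protects the terminal alkene and the electron-rich ring, and aryl silyl ethers withstand both media.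

Step 13
Reactants: 16 2-[2,4-bis(tert-butyldimethylsilyloxy)-5-(2-methylbut-3-en-2-yl)phenyl]acetic acid; 17 (R)-4-benzyloxazolidin-2-one
Product: 19 (R)-4-benzyl-3-{2-[2,4-bis(tert-butyldimethylsilyloxy)-5-(2-methylbut-3-en-2-yl)phenyl]acetyl}oxazolidin-2-one, via mixed pivalic anhydride 18 (not isolated)
Conditions: PivCl, Et3N, THF, −20 °C; then 17, LiCl, rt
Reagents that add atoms: pivaloyl chloride, CC(C)(C)C(Cl)=O (its atoms stay in intermediate 18 and leave as pivalic acid)
Why: N-Acylation of the oxazolidinone through the mixed anhydride; the hindered pivaloyl carbonyl directs attack to the arylacetyl carbonyl, and the conditions are free of fluoride and strong base.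

Step 14
Reactants: 19 (R)-4-benzyl-3-{2-[2,4-bis(tert-butyldimethylsilyloxy)-5-(2-methylbut-3-en-2-yl)phenyl]acetyl}oxazolidin-2-one; 7 6-(allyloxy)-3-(bromomethyl)-2-iodophenyl 4-chlorobenzenesulfonate
Product: 21 6-(allyloxy)-3-{(2R)-3-[(4R)-4-benzyl-2-oxooxazolidin-3-yl]-2-[2,4-bis(tert-butyldimethylsilyloxy)-5-(2-methylbut-3-en-2-yl)phenyl]-3-oxopropyl}-2-iodophenyl 4-chlorobenzenesulfonate, via sodium enolate 20 (not isolated)
Conditions: NaN(SiMe3)2, THF, −78 °C; then 7, −78 to −40 °C
Reagents that add atoms: sodium bis(trimethylsilyl)amide, C[Si](C)(C)N([Na])[Si](C)(C)C (sodium appears only in intermediate 20)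
Why: Evans alkylation; the chelated (Z)-enolate 20 is attacked by the benzylic bromide on the face away from the benzyl group of the auxiliary, which with the (4R)-auxiliary sets C3 as R (the descriptor is opposite to the familiar propionyl case because the aryl group outranks the new CH2Ar group); SN2 at the benzylic bromide is far faster than any attack on sulfonate or iodide at −78 °C.

Step 15
Reactants: 21 6-(allyloxy)-3-{(2R)-3-[(4R)-4-benzyl-2-oxooxazolidin-3-yl]-2-[2,4-bis(tert-butyldimethylsilyloxy)-5-(2-methylbut-3-en-2-yl)phenyl]-3-oxopropyl}-2-iodophenyl 4-chlorobenzenesulfonate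
Product: 22 6-(allyloxy)-3-{(2R)-2-[2,4-bis(tert-butyldimethylsilyloxy)-5-(2-methylbut-3-en-2-yl)phenyl]-3-hydroxypropyl}-2-iodophenyl 4-chlorobenzenesulfonate
Conditions: LiBH4, MeOH (1 equiv), THF, 0 °C
Reagents that add atoms: none
Why: Reductive cleavage of the N-acyl oxazolidinone to the primary alcohol with release of the auxiliary; the weakly basic hydride should not epimerise C3, which from here on has no carbonyl neighbour, and sulfonate, iodide, allyl and silyl ethers are not reduced.

Step 16
Reactants: 22 6-(allyloxy)-3-{(2R)-2-[2,4-bis(tert-butyldimethylsilyloxy)-5-(2-methylbut-3-en-2-yl)phenyl]-3-hydroxypropyl}-2-iodophenyl 4-chlorobenzenesulfonate; 23 2,2-dimethyloxetane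
Product: 27 4-{(3R)-7-(allyloxy)-3-[2,4-bis(tert-butyldimethylsilyloxy)-5-(2-methylbut-3-en-2-yl)phenyl]chroman-8-yl}-2-methylbutan-2-ol, via dimagnesiated sulfonate 24 (not isolated), via aryne magnesium alkoxide 25 (not isolated), via C8 arylmagnesium isoflavan 26 (not isolated)
Conditions: iPrMgCl (2.1 equiv), THF, −78 °C to rt; then CuI (10 mol %), 23 (3 equiv), rt to 40 °C; aq. NH4Cl
Reagents that add atoms: isopropylmagnesium chloride, CC(C)[Mg]Cl (magnesium appears only in intermediates 24 to 26)
Why: Proposed new method: the first equivalent of iPrMgCl forms the magnesium alkoxide and the second exchanges the iodine at C8a to give 24; on warming, the magnesium at C8a expels the neighbouring 4-chlorobenzenesulfonate from C8 and the C8–C8a aryne 25 forms. The tethered alkoxide adds to C8a in a 6-exo-dig closure (O1–C8a), which makes ring C and leaves the carbanion at C8 as the arylmagnesium 26; addition at C8 would need a seven-membered ring and would put the charge away from the C7 oxygen, so tether length and the inductive polarisation of a 3-alkoxyaryne act in the same direction. Under CuI catalysis 26 should open 23 by SN2 attack at the unsubstituted CH2–O carbon, which forms the C8–CH2 bond and gives the tertiary alkoxide of the chain directly. The closest known reaction types are aryne generation from 2-iodoaryl sulfonates by iodine–magnesium exchange with electrophilic capture of the adduct Grignard reagent, base-induced benzyne cyclisation of 3-arylpropanols to chromans, and CuI-catalysed opening of oxetanes by Grignard reagents; their union in one flask on this substrate is without precedent. No stereocentre is formed, and C3, which has no acidifying neighbour, is a bystander. The step needs addition at C8a only, secured as described, and preference of the C8 Grignard for the oxetane over the allyl ether, which rests on the poor leaving-group quality of an aryloxide in an unactivated allyl ether at 40 °C or below.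

Step 17
Reactants: 27 4-{(3R)-7-(allyloxy)-3-[2,4-bis(tert-butyldimethylsilyloxy)-5-(2-methylbut-3-en-2-yl)phenyl]chroman-8-yl}-2-methylbutan-2-ol
Product: 28 (3R)-3-[2,4-bis(tert-butyldimethylsilyloxy)-5-(2-methylbut-3-en-2-yl)phenyl]-8-(3-hydroxy-3-methylbutyl)chroman-7-ol
Conditions: Pd(PPh3)4 (5 mol %), morpholine, THF, rt
Reagents that add atoms: none
Why: Zerovalent palladium ionises the allyl aryl ether to a π-allyl complex, which morpholine intercepts (Tsuji–Trost deallylation); the 1,1-dimethylallyl group has no leaving group and is untouched, and the medium is neutral.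

Step 18
Reactants: 28 (3R)-3-[2,4-bis(tert-butyldimethylsilyloxy)-5-(2-methylbut-3-en-2-yl)phenyl]-8-(3-hydroxy-3-methylbutyl)chroman-7-ol
Product: 29 (3R)-3-[2,4-dihydroxy-5-(2-methylbut-3-en-2-yl)phenyl]-8-(3-hydroxy-3-methylbutyl)chroman-7-ol (target)
Conditions: Bu4NF, AcOH, THF, 0 °C to rt, under argon
Reagents that add atoms: none
Why: Fluoride cleaves both aryl silyl ethers; buffering with acetic acid keeps the resorcinol protonated and so limits its oxidation, and no acid strong enough to cyclise the tertiary alcohol or the 1,1-dimethylallyl group is present.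

## Compound list

1 | isovanillin (3-hydroxy-4-methoxybenzaldehyde) | COc1ccc(C=O)cc1O | starting material
2 | 3-hydroxy-2-iodo-4-methoxybenzaldehyde | COc1ccc(C=O)c(I)c1O | intermediate
3 | 3-formyl-2-iodo-6-methoxyphenyl 4-chlorobenzenesulfonate | COc1ccc(C=O)c(I)c1OS(=O)(=O)c1ccc(Cl)cc1 | intermediate
4 | 3-formyl-6-hydroxy-2-iodophenyl 4-chlorobenzenesulfonate | O=Cc1ccc(O)c(OS(=O)(=O)c2ccc(Cl)cc2)c1I | intermediate
5 | 6-(allyloxy)-3-formyl-2-iodophenyl 4-chlorobenzenesulfonate | C=CCOc1ccc(C=O)c(I)c1OS(=O)(=O)c1ccc(Cl)cc1 | intermediate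
6 | 6-(allyloxy)-3-(hydroxymethyl)-2-iodophenyl 4-chlorobenzenesulfonate | C=CCOc1ccc(CO)c(I)c1OS(=O)(=O)c1ccc(Cl)cc1 | intermediate
7 | 6-(allyloxy)-3-(bromomethyl)-2-iodophenyl 4-chlorobenzenesulfonate | C=CCOc1ccc(CBr)c(I)c1OS(=O)(=O)c1ccc(Cl)cc1 | intermediate
8 | 2,4-dihydroxybenzaldehyde | O=Cc1ccc(O)cc1O | starting material
9 | 1-bromo-3-methylbut-2-ene | CC(C)=CCBr | starting material
10 | 2-hydroxy-4-[(3-methylbut-2-en-1-yl)oxy]benzaldehyde | CC(C)=CCOc1ccc(C=O)c(O)c1 | intermediate
11 | 2-(tert-butyldimethylsilyloxy)-4-[(3-methylbut-2-en-1-yl)oxy]benzaldehyde | CC(C)=CCOc1ccc(C=O)c(O[Si](C)(C)C(C)(C)C)c1 | intermediate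
12 | 2-(tert-butyldimethylsilyloxy)-4-hydroxy-5-(2-methylbut-3-en-2-yl)benzaldehyde | C=CC(C)(C)c1cc(C=O)c(O[Si](C)(C)C(C)(C)C)cc1O | intermediate
13 | 2,4-bis(tert-butyldimethylsilyloxy)-5-(2-methylbut-3-en-2-yl)benzaldehyde | C=CC(C)(C)c1cc(C=O)c(O[Si](C)(C)C(C)(C)C)cc1O[Si](C)(C)C(C)(C)C | intermediate
14 | 1,5-bis(tert-butyldimethylsilyloxy)-2-(2-methoxyethenyl)-4-(2-methylbut-3-en-2-yl)benzene (E/Z mixture) | C=CC(C)(C)c1cc(C=COC)c(O[Si](C)(C)C(C)(C)C)cc1O[Si](C)(C)C(C)(C)C | intermediate
15 | 2-[2,4-bis(tert-butyldimethylsilyloxy)-5-(2-methylbut-3-en-2-yl)phenyl]acetaldehyde | C=CC(C)(C)c1cc(CC=O)c(O[Si](C)(C)C(C)(C)C)cc1O[Si](C)(C)C(C)(C)C | intermediate (not isolated)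
16 | 2-[2,4-bis(tert-butyldimethylsilyloxy)-5-(2-methylbut-3-en-2-yl)phenyl]acetic acid | C=CC(C)(C)c1cc(CC(=O)O)c(O[Si](C)(C)C(C)(C)C)cc1O[Si](C)(C)C(C)(C)C | intermediate
17 | (R)-4-benzyloxazolidin-2-one | O=C1N[C@H](Cc2ccccc2)CO1 | starting material
18 | 2-[2,4-bis(tert-butyldimethylsilyloxy)-5-(2-methylbut-3-en-2-yl)phenyl]acetic pivalic anhydride | C=CC(C)(C)c1cc(CC(=O)OC(=O)C(C)(C)C)c(O[Si](C)(C)C(C)(C)C)cc1O[Si](C)(C)C(C)(C)C | intermediate (not isolated)
19 | (R)-4-benzyl-3-{2-[2,4-bis(tert-butyldimethylsilyloxy)-5-(2-methylbut-3-en-2-yl)phenyl]acetyl}oxazolidin-2-one | C=CC(C)(C)c1cc(CC(=O)N2[C@H](Cc3ccccc3)COC2=O)c(O[Si](C)(C)C(C)(C)C)cc1O[Si](C)(C)C(C)(C)C | intermediate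
20 | sodium (Z)-enolate of 19 | [Na]O/C(=C\c1cc(C(C)(C)C=C)c(O[Si](C)(C)C(C)(C)C)cc1O[Si](C)(C)C(C)(C)C)N1[C@H](Cc2ccccc2)COC1=O | intermediate (not isolated)
21 | 6-(allyloxy)-3-{(2R)-3-[(4R)-4-benzyl-2-oxooxazolidin-3-yl]-2-[2,4-bis(tert-butyldimethylsilyloxy)-5-(2-methylbut-3-en-2-yl)phenyl]-3-oxopropyl}-2-iodophenyl 4-chlorobenzenesulfonate | C=CCOc1ccc(C[C@@H](C(=O)N2[C@H](Cc3ccccc3)COC2=O)c2cc(C(C)(C)C=C)c(O[Si](C)(C)C(C)(C)C)cc2O[Si](C)(C)C(C)(C)C)c(I)c1OS(=O)(=O)c1ccc(Cl)cc1 | intermediate
22 | 6-(allyloxy)-3-{(2R)-2-[2,4-bis(tert-butyldimethylsilyloxy)-5-(2-methylbut-3-en-2-yl)phenyl]-3-hydroxypropyl}-2-iodophenyl 4-chlorobenzenesulfonate | OC[C@H](Cc1ccc(OCC=C)c(OS(=O)(=O)c2ccc(Cl)cc2)c1I)c1cc(C(C)(C)C=C)c(O[Si](C)(C)C(C)(C)C)cc1O[Si](C)(C)C(C)(C)C | intermediate (precursor of the key step)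
23 | 2,2-dimethyloxetane | CC1(C)CCO1 | starting material
24 | chloromagnesium alkoxide of 22 with MgCl in place of iodine at C8a | Cl[Mg]OC[C@H](Cc1ccc(OCC=C)c(OS(=O)(=O)c2ccc(Cl)cc2)c1[Mg]Cl)c1cc(C(C)(C)C=C)c(O[Si](C)(C)C(C)(C)C)cc1O[Si](C)(C)C(C)(C)C | intermediate (not isolated)
25 | C8–C8a aryne with the tethered chloromagnesium alkoxide | Cl[Mg]OC[C@H](CC1=CC=C(OCC=C)C#C1)c1cc(C(C)(C)C=C)c(O[Si](C)(C)C(C)(C)C)cc1O[Si](C)(C)C(C)(C)C | intermediate (not isolated)
26 | {(3R)-7-(allyloxy)-3-[2,4-bis(tert-butyldimethylsilyloxy)-5-(2-methylbut-3-en-2-yl)phenyl]chroman-8-yl}magnesium chloride | C=CC(C)(C)c1cc([C@@H]2COc3c(C2)ccc(OCC=C)c3[Mg]Cl)c(O[Si](C)(C)C(C)(C)C)cc1O[Si](C)(C)C(C)(C)C | intermediate (not isolated)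
27 | 4-{(3R)-7-(allyloxy)-3-[2,4-bis(tert-butyldimethylsilyloxy)-5-(2-methylbut-3-en-2-yl)phenyl]chroman-8-yl}-2-methylbutan-2-ol | C=CC(C)(C)c1cc([C@@H]2COc3c(C2)ccc(OCC=C)c3CCC(C)(C)O)c(O[Si](C)(C)C(C)(C)C)cc1O[Si](C)(C)C(C)(C)C | intermediate (product of the key step)
28 | (3R)-3-[2,4-bis(tert-butyldimethylsilyloxy)-5-(2-methylbut-3-en-2-yl)phenyl]-8-(3-hydroxy-3-methylbutyl)chroman-7-ol | C=CC(C)(C)c1cc([C@@H]2COc3c(C2)ccc(O)c3CCC(C)(C)O)c(O[Si](C)(C)C(C)(C)C)cc1O[Si](C)(C)C(C)(C)C | intermediate
29 | (3R)-3-[2,4-dihydroxy-5-(2-methylbut-3-en-2-yl)phenyl]-8-(3-hydroxy-3-methylbutyl)chroman-7-ol | C=CC(C)(C)c1cc([C@@H]2COc3c(ccc(O)c3CCC(C)(C)O)C2)c(O)cc1O | target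

## Step count and least certain steps

Total step count: 18. Longest linear sequence: 12 steps (steps 7 to 18, from 8). The ring A branch (steps 1 to 6) joins at step 14.

**Step 16 (key step, new method).** Two processes are most likely to fail.
- The C8 Grignard reagent is flanked by two oxygen substituents and may open the oxetane too slowly. Protonation on work-up, copper-mediated coupling with the 2-iodopropane from the exchange, or allyl transfer from an aryl allyl ether could then win.
- The aryne may be captured intermolecularly by arylmagnesium species before the poorly nucleophilic magnesium alkoxide closes ring C.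

Fallback, from 22 back to 27, in two operations of known type: the exchange and cyclisation are run as above, but the C8 Grignard reagent is quenched with iodine. This should give (3R)-7-(allyloxy)-3-[2,4-bis(tert-butyldimethylsilyloxy)-5-(2-methylbut-3-en-2-yl)phenyl]-8-iodochroman F1. The chain is then attached by B-alkyl Suzuki–Miyaura coupling of F1 with 4-(9-borabicyclo[3.3.1]nonan-9-yl)-2-methylbutan-2-ol F2, made in the flask from 2-methylbut-3-en-2-ol and excess 9-BBN (Pd(dppf)Cl2, K3PO4, THF/H2O, 50 °C), which returns to 27.

**Step 3.** BBr3 may attack the aldehyde (conversion into a benzal bromide), the sulfonate may be cleaved or shifted, or demethylation of the electron-poor ether may stall. Fallback, from 2 back to 5, with the order inverted: AlCl3 in pyridine, assisted by the free neighbouring hydroxyl, should demethylate 2 to 3,4-dihydroxy-2-iodobenzaldehyde F3. The more acidic 4-hydroxyl (para to the formyl group) is allylated selectively (allyl bromide, Li2CO3, DMF) to 4-(allyloxy)-3-hydroxy-2-iodobenzaldehyde F4, and sulfonylation as in step 2 gives 5.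

**Step 9.** Regiocontrol may be lost (migration to C3), the ortho-(1,1-dimethylallyl)phenol may react further at 190 °C (cyclisation onto the alkene, abnormal Claisen rearrangement), or the silyl group may move between phenols. Fallback, from 8 back to 13, without a sigmatropic step: bromination (N-bromosuccinimide, MeCN, 0 °C) should give 5-bromo-2,4-dihydroxybenzaldehyde F5. A γ-selective Suzuki–Miyaura coupling with 3-methylbut-2-enylboronic acid pinacol ester (Pd(OAc)2, a bulky biaryl dialkylphosphine, K3PO4, THF/H2O) transfers the tertiary allyl terminus and gives 2,4-dihydroxy-5-(2-methylbut-3-en-2-yl)benzaldehyde F6. Double silylation (TBSOTf, 2,6-lutidine) gives 13.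

**Step 14.** The ortho silyloxy group twists the aryl ring of the enolate, which may slow the alkylation and erode facial selectivity. The acidic α-aryl imide product may also epimerise with residual base. Fallback, from 16 and 7 back to 22, with a recoverable chiral base in place of the covalent auxiliary: the dilithium enediolate of 16 is formed with n-BuLi and a C2-symmetric chiral tetramine (the enantiomer leading to the R acid) and alkylated with 7. This gives (2R)-3-[4-(allyloxy)-3-(4-chlorophenylsulfonyloxy)-2-iodophenyl]-2-[2,4-bis(tert-butyldimethylsilyloxy)-5-(2-methylbut-3-en-2-yl)phenyl]propanoic acid F7. Methylation (TMSCHN2, MeOH/toluene) gives the methyl ester F8, and LiBH4 reduction gives 22.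

## Further compounds

F1 | step 16 | (3R)-7-(allyloxy)-3-[2,4-bis(tert-butyldimethylsilyloxy)-5-(2-methylbut-3-en-2-yl)phenyl]-8-iodochroman | C=CC(C)(C)c1cc([C@@H]2COc3c(C2)ccc(OCC=C)c3I)c(O[Si](C)(C)C(C)(C)C)cc1O[Si](C)(C)C(C)(C)C
F2 | step 16 | 4-(9-borabicyclo[3.3.1]nonan-9-yl)-2-methylbutan-2-ol | CC(C)(O)CCB1C2CCCC1CCC2
F3 | step 3 | 3,4-dihydroxy-2-iodobenzaldehyde | O=Cc1ccc(O)c(O)c1I
F4 | step 3 | 4-(allyloxy)-3-hydroxy-2-iodobenzaldehyde | C=CCOc1ccc(C=O)c(I)c1O
F5 | step 9 | 5-bromo-2,4-dihydroxybenzaldehyde | O=Cc1cc(Br)c(O)cc1O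
F6 | step 9 | 2,4-dihydroxy-5-(2-methylbut-3-en-2-yl)benzaldehyde | C=CC(C)(C)c1cc(C=O)c(O)cc1O
F7 | step 14 | (2R)-3-[4-(allyloxy)-3-(4-chlorophenylsulfonyloxy)-2-iodophenyl]-2-[2,4-bis(tert-butyldimethylsilyloxy)-5-(2-methylbut-3-en-2-yl)phenyl]propanoic acid | C=CCOc1ccc(C[C@@H](C(=O)O)c2cc(C(C)(C)C=C)c(O[Si](C)(C)C(C)(C)C)cc2O[Si](C)(C)C(C)(C)C)c(I)c1OS(=O)(=O)c1ccc(Cl)cc1
F8 | step 14 | methyl (2R)-3-[4-(allyloxy)-3-(4-chlorophenylsulfonyloxy)-2-iodophenyl]-2-[2,4-bis(tert-butyldimethylsilyloxy)-5-(2-methylbut-3-en-2-yl)phenyl]propanoate | C=CCOc1ccc(C[C@@H](C(=O)OC)c2cc(C(C)(C)C=C)c(O[Si](C)(C)C(C)(C)C)cc2O[Si](C)(C)C(C)(C)C)c(I)c1OS(=O)(=O)c1ccc(Cl)cc1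
A1 | alternative 1 | 6-[(2R)-2-{2,4-bis(tert-butyldimethylsilyloxy)-5-(2-methylbut-3-en-2-yl)phenyl}-3-(tert-butyldimethylsilyloxy)propyl]-2-[3-methyl-3-(triethylsilyloxy)butyl]-3-(triisopropylsilyloxy)phenol | CC(C)[Si](C(C)C)(C(C)C)Oc1ccc(C[C@@H](CO[Si](C)(C)C(C)(C)C)c2cc(C(C)(C)C=C)c(O[Si](C)(C)C(C)(C)C)cc2O[Si](C)(C)C(C)(C)C)c(O)c1CCC(C)(C)O[Si](CC)(CC)CC
A2 | alternative 1 | (3E,6R)-6-[2,4-bis(tert-butyldimethylsilyloxy)-5-(2-methylbut-3-en-2-yl)phenyl]-7-(tert-butyldimethylsilyloxy)-1-diazohept-3-en-2-one | [N-]=[N+]=CC(=O)/C=C/C[C@@H](CO[Si](C)(C)C(C)(C)C)c1cc(C(C)(C)C=C)c(O[Si](C)(C)C(C)(C)C)cc1O[Si](C)(C)C(C)(C)C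
A3 | alternative 1 | triethyl{[2-methyl-6-(triisopropylsilyloxy)hex-5-yn-2-yl]oxy}silane | CC(C)[Si](C(C)C)(C(C)C)OC#CCCC(C)(C)O[Si](CC)(CC)CC
A4 | alternative 2 | methyl (2R,3S)-2-{2,4-bis(tert-butyldimethylsilyloxy)-3-[3-methyl-3-(triethylsilyloxy)butyl]phenyl}-6-(tert-butyldimethylsilyloxy)-5-(2-methylbut-3-en-2-yl)-2,3-dihydrobenzofuran-3-carboxylate (cis) | COC(=O)[C@@H]1[C@H](c2ccc(O[Si](C)(C)C(C)(C)C)c(CCC(C)(C)O[Si](CC)(CC)CC)c2O[Si](C)(C)C(C)(C)C)Oc2cc(O[Si](C)(C)C(C)(C)C)c(C(C)(C)C=C)cc12
A5 | alternative 2 | methyl 2-diazo-2-{2-[(2,4-bis(tert-butyldimethylsilyloxy)-3-[3-methyl-3-(triethylsilyloxy)butyl]benzyl)oxy]-4-(tert-butyldimethylsilyloxy)-5-(2-methylbut-3-en-2-yl)phenyl}acetate | COC(=O)C(=[N+]=[N-])c1cc(C(C)(C)C=C)c(O[Si](C)(C)C(C)(C)C)cc1OCc1ccc(O[Si](C)(C)C(C)(C)C)c(CCC(C)(C)O[Si](CC)(CC)CC)c1O[Si](C)(C)C(C)(C)C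
A6 | alternative 3 | 2-[(1R)-1-{2,4-bis(methoxymethoxy)-5-(2-methylbut-3-en-2-yl)phenyl}-2-{2,4-bis(tert-butyldimethylsilyloxy)-3-[3-methyl-3-(triethylsilyloxy)butyl]phenyl}ethyl]-4,4,5,5-tetramethyl-1,3,2-dioxaborolane | CC1(C)OB(OC1(C)C)[C@H](Cc1ccc(O[Si](C)(C)C(C)(C)C)c(CCC(C)(C)O[Si](CC)(CC)CC)c1O[Si](C)(C)C(C)(C)C)c1cc(C(C)(C)C=C)c(OCOC)cc1OCOC
A7 | alternative 3 | 4,4,5,5-tetramethyl-2-vinyl-1,3,2-dioxaborolane | C=CB1OC(C)(C)C(C)(C)O1
A8 | alternative 3 | 1-bromo-2,4-bis(tert-butyldimethylsilyloxy)-3-[3-methyl-3-(triethylsilyloxy)butyl]benzene | Brc1ccc(O[Si](C)(C)C(C)(C)C)c(CCC(C)(C)O[Si](CC)(CC)CC)c1O[Si](C)(C)C(C)(C)C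
A9 | alternative 3 | [2,4-bis(methoxymethoxy)-5-(2-methylbut-3-en-2-yl)phenyl]lithium | [Li]c1cc(C(C)(C)C=C)c(OCOC)cc1OCOC
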